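Remark on the chemistry: the target has no stereocentre and no stereogenic double bond (the prenyl alkene ends in two methyl groups), so it is achiral and the route needs no stereocontrol.

## Analysis of the target

The target 14 is a flavone: a benzopyran-4-one (rings A and C) with a 2,4-dihydroxyphenyl ring B on C2, a prenyl (3-methylbut-2-enyl) chain on C3, a hydroxyl on C5 that is hydrogen-bonded to the C4 carbonyl, and a methoxy group on C7. There is no stereocentre, so the problem is one of connectivity and of telling functional groups apart. The sensitive groups are the trisubstituted prenyl alkene, which can hydrate, add acid or cyclise onto a phenol under strong acid and does not survive hydrogenation or strong oxidants, and the three free phenols on two electron-rich rings. Four ring oxygens must end as three hydroxyls and one methyl ether, which rules out a late demethylation. The prenyl group must be attached to C3, a hindered sp2 carbon between the C4 carbonyl and the twisted ring B, and the last deprotection must leave the alkene untouched. The strategy rests on two features: C4 is a single carbonyl carbon between C4a of ring A and C3, and ring A carries oxygen on both carbons ortho to C4a (O1 on C8a and the hydroxyl on C5), with the methoxy group para to C4a. Cutting C4a–C4, C4–C3 and O1–C2 therefore turns ring A into the symmetric 2-iodo-5-methoxyresorcinol 2, C4 into carbon monoxide 6, and C2, C3 and ring B into the aryl acetylene 5. Because 2 is symmetric, either hydroxyl can close the pyranone and the other becomes the 5-OH.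

## Retrosynthetic reasoning

**14 ⇒ 13.** The three phenols are masked as methoxymethyl acetals in 13. This acetal survives amine bases, palladium, carbon monoxide and lithium amides, and it is cleaved by mild acid that leaves the 7-methyl ether alone. The forward step must remove three acetals without protonating the prenyl alkene.

**13 ⇒ 10 + 11.** The C3–C1″ bond is cut. C3–H is the only C–H on the pyranone ring and can be removed by a hindered lithium amide to give the vinyl-lithium 12, so the flavone can be built first without the acid- and metal-sensitive prenyl group. This order is also forced: the annulation that makes the flavone needs a terminal alkyne, so C3 must carry hydrogen when the ring is formed. The forward step must alkylate at the primary carbon of 11 and not at its tertiary end.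

**10 ⇒ 9.** Only the O–C bond of the acetal on the 5-oxygen is cut. The free 5-OH of 9 would consume base and the resulting phenoxide would disfavour a second deprotonation at C3, so it is capped first.

**9 ⇒ 2 + 6 + 5 (key disconnection).** Three bonds are cut at once: C4a–C4, C4–C3 and O1–C2. This takes the whole pyranone ring apart into an aryl iodide (2), a one-carbon unit at the carbonyl oxidation level (6) and a terminal alkyne (5), three pieces of very different size and all simple. Cutting elsewhere, for example at C2–C1′ or within ring A, would leave a preformed chromone or a substituted acetophenone that must itself be made with the four oxygens already differentiated. The forward reaction must go through the ynone 7 rather than a direct aryl–alkyne coupling, and must close the six-membered ring through the amine adduct 8 rather than a five-membered aurone ring.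

**2 ⇒ 1.** The C–I bond is cut. The carbon between the two hydroxyls of 1 is ortho to both and para to the methoxy group, and phenoxide-type iodination of resorcinols goes to that position. The forward step must stop at mono-iodination.

**5 ⇒ 4 ⇒ 3.** The alkyne carbon–carbon triple bond is traced back to the aldehyde carbon of 4 by one-carbon homologation with a diazophosphonate, and 4 to 3 by protection of both phenols. Ring B is thus bought with both oxygens in place and needs no ring-forming chemistry.

## Alternatives that were turned down

**Alternative 1:** Three-component arylation and prenylation of a preformed chromone.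
- **Disconnection and key step:** C2–C1′ and C3–C1″ are cut from 7-methoxy-5-(methoxymethoxy)chromen-4-one A1. A copper-mediated conjugate addition of the aryl Grignard reagent A2 to C2 of A1, then trapping of the C3 enolate with prenyl bromide 11, would give the racemic trans-chromanone A3. Dehydrogenation across C2–C3 would lead to 13.
- **For:** both substituents on the pyranone double bond are attached in one flask, with no carbon monoxide and no separate protection and lithiation. On attaching the prenyl group it is more direct than the chosen route.
- **Against:** A3 is at the wrong oxidation level, so two stereocentres are made only to be destroyed. Dehydrogenating a 2,3-disubstituted chromanone next to the allylic C–H bonds of a prenyl group and an electron-rich ring B is unreliable. The enolate is a β-aryloxy enolate and can open to a chalcone phenoxide. Copper and magnesium enolates alkylate slowly with allylic halides, and a silyl chloride additive would trap the enolate on oxygen. A1 needs several steps and A2 needs a brominated, protected resorcinol.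
- **Comparison:** about nine steps against seven. The chosen strategy ends at the flavone oxidation level directly and draws ring A from a one-step symmetric iodide.

**Alternative 2:** Carbene-catalysed hydroacylation of a tethered enyne.
- **Disconnection and key step:** C3–C4 is cut, with the O1–C2 ether bond already in place. A carbene catalyst would turn the aldehyde of the aryl propargylic ether A4 into an acyl anion equivalent, which adds to the tethered alkyne and closes the dihydropyranone. The product A5 carries an exocyclic 3-methylbut-2-enylidene group on C3, and base-mediated migration of that double bond into the ring would give 13.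
- **For:** metal-free, fully atom-economical, no gas, and all prenyl carbons arrive with the ring closure, so no C3 lithiation is needed. On these points it is stronger than the chosen route.
- **Against:** A4 contains a secondary ether that is both benzylic (to a 2,4-dioxygenated ring) and propargylic, joined to a hindered, chelated salicylaldehyde phenol. Making that bond invites ionisation, elimination and rearrangement. The aldehyde has two ortho oxygens and is electron-rich, so formation of the acyl anion equivalent should be slow, and the conjugated enyne offers more than one site of attack. The cross-conjugated dienone A5 can also close by oxa-6π electrocyclisation to a 2H-pyran instead of isomerising.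
- **Comparison:** about ten steps with two uncertain ones. The chosen strategy offers instead a ring construction of a well-known type from a symmetric, trivially made ring A piece.

**Alternative 3:** Ring B built by Diels–Alder aromatisation.
- **Disconnection and key step:** ring B is cut at C1′–C2′ and C5′–C6′. The 2-ethynylchromone A6 would undergo [4+2] cycloaddition with the electron-rich diene A7, and loss of the acetal methoxy group with desilylation would aromatise the adduct to A8. Cleavage of the one remaining acetal would give 14.
- **For:** the polarity of both partners fixes the 2′,4′-dioxygenation pattern, and the ring B phenols emerge free. Only the most labile, carbonyl-assisted acetal is left to remove next to the prenyl group, so the end-game is milder than in the chosen route.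
- **Against:** A6 already contains the chromone, the C3 prenyl group and a C2 alkyne, so all the difficulties of the A/C system must be solved before the key step. The alkyne is only vinylogously activated and A7 is heat- and moisture-sensitive. Conjugate addition at C2 of the chromone and alternative elimination during aromatisation (leaving a methyl ether) are likely side paths.
- **Comparison:** more than ten steps. The chosen strategy buys ring B as an aromatic aldehyde and spends its one risky step on forming the pyranone.

Key step: step 4

## Route

Step 1
Reactants: 1 5-methoxyresorcinol (5-methoxybenzene-1,3-diol)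
Product: 2 2-iodo-5-methoxybenzene-1,3-diol
Conditions: I2 (1.0 equiv), NaHCO3 (1.1 equiv), THF/H2O 1:1, 0 °C
Reagents that add atoms: iodine, II
Why: Electrophilic aromatic iodination through the phenoxide in aqueous hydrogencarbonate, the conditions under which resorcinol and 5-substituted resorcinols are iodinated between the two hydroxyls; that carbon is ortho to both hydroxyls and para to the methoxy group. One equivalent of iodine at 0 °C limits di-iodination.

Step 2
Reactants: 3 2,4-dihydroxybenzaldehyde
Product: 4 2,4-bis(methoxymethoxy)benzaldehyde
Conditions: NaH (2.4 equiv), DMF, 0 °C; MOMCl (2.4 equiv), 0 °C → rt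
Reagents that add atoms: chloromethyl methyl ether, COCCl
Why: Williamson-type O-alkylation of both phenoxides; full deprotonation with NaH is chosen because the 2-OH is hydrogen-bonded to the aldehyde and reacts slowly with amine bases. The aldehyde has no α-hydrogen and is not affected.

Step 3
Reactants: 4 2,4-bis(methoxymethoxy)benzaldehyde
Product: 5 1-ethynyl-2,4-bis(methoxymethoxy)benzene
Conditions: dimethyl (1-diazo-2-oxopropyl)phosphonate (1.3 equiv), K2CO3 (2 equiv), MeOH, 0 °C → rt
Reagents that add atoms: dimethyl (1-diazo-2-oxopropyl)phosphonate, CC(=O)C(=[N+]=[N-])P(=O)(OC)OC
Why: Ohira–Bestmann homologation: methanolysis of the reagent gives the diazomethylphosphonate anion, which adds to the aldehyde in Horner–Wadsworth–Emmons fashion; loss of N2 and a 1,2-hydrogen shift of the alkylidene carbene give the terminal alkyne. The acetals are stable to K2CO3 in methanol.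

Step 4
Reactants: 2 2-iodo-5-methoxybenzene-1,3-diol; 5 1-ethynyl-2,4-bis(methoxymethoxy)benzene; 6 carbon monoxide
Product: 9 2-[2,4-bis(methoxymethoxy)phenyl]-5-hydroxy-7-methoxychromen-4-one, via aryl ynone 7 (not isolated), via diethylamino enaminone 8 (not isolated)
Conditions: PdCl2(PPh3)2 (5 mol %), CO (5 bar), Et2NH (excess), DMF, 80 °C, no copper salt
Reagents that add atoms: none
Why: Pd(0) formed in the flask adds oxidatively to the C–I bond of 2, and CO (6) inserts to give an aroylpalladium(II) iodide. The amine-deprotonated alkyne 5 is transferred to palladium and reductive elimination gives ynone 7, which forms C4a–C4 and C4–C3 with the CO carbon as C4. Diethylamine adds to the β-carbon of 7 to give enaminone 8, and one of the two equivalent ortho-hydroxyls then attacks the same carbon and expels the amine, closing the pyranone through O1–C2 in the 6-endo mode by addition–elimination. The closest known reaction type is the palladium-catalysed carbonylative Sonogashira annulation of o-iodophenols with terminal acetylenes in a secondary amine, which gives flavones directly. No stereocentre is formed. Carbonylation must outrun direct alkynylation, which would lead to a 2-arylbenzofuran: CO pressure, the absence of copper, and the two ortho oxygens that crowd the aryl–palladium species and make the electron-rich aryl group migrate readily to CO all favour insertion. The 6-endo closure must outrun 5-exo closure to an aurone: in 8 only the amine-bearing β-carbon is electrophilic, so the phenol can only form the six-membered ring. Ring A poses no regiochemical question, because 2 is symmetric and whichever hydroxyl closes the ring leaves the other as the hydrogen-bonded 5-OH of 9.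

Step 5
Reactants: 9 2-[2,4-bis(methoxymethoxy)phenyl]-5-hydroxy-7-methoxychromen-4-one
Product: 10 2-[2,4-bis(methoxymethoxy)phenyl]-7-methoxy-5-(methoxymethoxy)chromen-4-one
Conditions: NaH (1.5 equiv), DMF, 0 °C; MOMCl (1.5 equiv), 0 °C → rt
Reagents that add atoms: chloromethyl methyl ether, COCCl
Why: Williamson-type O-alkylation; the peri hydroxyl is hydrogen-bonded to the C4 carbonyl and needs irreversible deprotonation before it reacts. Capping it removes the only acidic O–H before the amide base of step 6.

Step 6
Reactants: 10 2-[2,4-bis(methoxymethoxy)phenyl]-7-methoxy-5-(methoxymethoxy)chromen-4-one; 11 prenyl bromide (1-bromo-3-methylbut-2-ene)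
Product: 13 2-[2,4-bis(methoxymethoxy)phenyl]-7-methoxy-5-(methoxymethoxy)-3-(3-methylbut-2-enyl)chromen-4-one, via 3-lithioflavone 12 (not isolated)
Conditions: LDA (1.3 equiv), THF, −78 °C, 30 min; then 11 (2 equiv), −78 → 0 °C
Reagents that add atoms: none
Why: The hindered amide removes the only vinylic C–H of the pyranone (C3–H, α to the carbonyl) to give vinyl-lithium 12, the known C3 lithiation of 5-alkoxyflavones; SN2 alkylation at the primary carbon of the allylic bromide forms C3–C1″. LDA at −78 °C does not metalate the acetal-bearing arenes, and 12 is kept cold so that the pyranone does not open.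

Step 7
Reactants: 13 2-[2,4-bis(methoxymethoxy)phenyl]-7-methoxy-5-(methoxymethoxy)-3-(3-methylbut-2-enyl)chromen-4-one
Product: 14 2-(2,4-dihydroxyphenyl)-5-hydroxy-7-methoxy-3-(3-methylbut-2-enyl)chromen-4-one
Conditions: conc. HCl (cat.), MeOH/THF, 40 °C
Reagents that add atoms: none
Why: Acid-catalysed transacetalisation in methanol cleaves the three MOM ethers; the carbonyl-assisted peri acetal on C5 goes first and the two on ring B need gentle warming. The 7-methyl ether is inert, and at this acidity and temperature protonation of the trisubstituted alkene should be slow compared with acetal cleavage.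

## Compound list

1 | 5-methoxyresorcinol (5-methoxybenzene-1,3-diol) | COc1cc(O)cc(O)c1 | starting material
2 | 2-iodo-5-methoxybenzene-1,3-diol | COc1cc(O)c(I)c(O)c1 | intermediate
3 | 2,4-dihydroxybenzaldehyde | O=Cc1ccc(O)cc1O | starting material
4 | 2,4-bis(methoxymethoxy)benzaldehyde | COCOc1ccc(C=O)c(OCOC)c1 | intermediate
5 | 1-ethynyl-2,4-bis(methoxymethoxy)benzene | COCOc1ccc(C#C)c(OCOC)c1 | intermediate
6 | carbon monoxide | [C-]#[O+] | starting material
7 | 3-[2,4-bis(methoxymethoxy)phenyl]-1-(2,6-dihydroxy-4-methoxyphenyl)prop-2-yn-1-one | COCOc1ccc(C#CC(=O)c2c(O)cc(OC)cc2O)c(OCOC)c1 | intermediate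
8 | (E)-3-[2,4-bis(methoxymethoxy)phenyl]-3-(diethylamino)-1-(2,6-dihydroxy-4-methoxyphenyl)prop-2-en-1-one | CCN(CC)/C(c1ccc(OCOC)cc1OCOC)=C/C(=O)c1c(O)cc(OC)cc1O | intermediate
9 | 2-[2,4-bis(methoxymethoxy)phenyl]-5-hydroxy-7-methoxychromen-4-one | COCOc1ccc(-c2cc(=O)c3c(O)cc(OC)cc3o2)c(OCOC)c1 | intermediate
10 | 2-[2,4-bis(methoxymethoxy)phenyl]-7-methoxy-5-(methoxymethoxy)chromen-4-one | COCOc1ccc(-c2cc(=O)c3c(OCOC)cc(OC)cc3o2)c(OCOC)c1 | intermediate
11 | prenyl bromide (1-bromo-3-methylbut-2-ene) | CC(C)=CCBr | starting material
12 | [2-[2,4-bis(methoxymethoxy)phenyl]-7-methoxy-5-(methoxymethoxy)-4-oxochromen-3-yl]lithium | COCOc1ccc(-c2oc3cc(OC)cc(OCOC)c3c(=O)c2[Li])c(OCOC)c1 | intermediate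
13 | 2-[2,4-bis(methoxymethoxy)phenyl]-7-methoxy-5-(methoxymethoxy)-3-(3-methylbut-2-enyl)chromen-4-one | COCOc1ccc(-c2oc3cc(OC)cc(OCOC)c3c(=O)c2CC=C(C)C)c(OCOC)c1 | intermediate
14 | 2-(2,4-dihydroxyphenyl)-5-hydroxy-7-methoxy-3-(3-methylbut-2-enyl)chromen-4-one | COc1cc(O)c2c(=O)c(CC=C(C)C)c(-c3ccc(O)cc3O)oc2c1 | target

## Step count and least certain steps

Total step count: 7. Longest linear sequence: 6 steps (3 → 4 → 5 → 9 → 10 → 13 → 14; steps 2 to 7).

**Step 4 (key step).**
- Risk: the catalytic cycle may leak into direct, non-carbonylative alkynylation followed by cyclisation to a benzofuran, into capture of the aroylpalladium species by diethylamine, or into reductive loss of iodine. The cause is that oxidative addition to a very electron-rich, phenoxide-bearing aryl iodide is slow and the two free hydroxyls can bind palladium.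
- Fallback (classical chalcone route, no palladium and no CO): it sets out from aldehyde 4 and rejoins at 10. Commercial 1-(2,6-dihydroxy-4-methoxyphenyl)ethanone F1 is treated with MOMCl and i-Pr2NEt (CH2Cl2, 0 °C) to give 1-[2-hydroxy-4-methoxy-6-(methoxymethoxy)phenyl]ethanone F2; only one hydroxyl reacts readily because the other stays chelated to the ketone. Claisen–Schmidt condensation of F2 with 4 (KOH, EtOH, rt) should give (E)-3-[2,4-bis(methoxymethoxy)phenyl]-1-[2-hydroxy-4-methoxy-6-(methoxymethoxy)phenyl]prop-2-en-1-one F3. Oxidative cyclisation of F3 (cat. I2, DMSO, 120 °C) should give 10, which makes step 5 unnecessary. If the peri acetal were lost in that step, the product would be 9 and the route would be rejoined one step earlier.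

**Step 1.**
- Risk: iodination at a carbon between a hydroxyl and the methoxy group, or double iodination, because all three free ring positions are activated by three oxygen donors.
- Fallback (directed metalation instead of electrophilic substitution): it sets out from 1 and rejoins at 2. Double protection (NaH, MOMCl, DMF) gives 1-methoxy-3,5-bis(methoxymethoxy)benzene F4. Lithiation with n-BuLi (THF, 0 °C) goes to the carbon between the two chelating acetals, and an iodine quench at −78 °C gives 2-iodo-5-methoxy-1,3-bis(methoxymethoxy)benzene F5. Brief treatment with HCl in MeOH at rt should release 2.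

**Step 6.**
- Risk: alkylation at the tertiary end of the allylic bromide (SN2′), incomplete metalation, or opening of the lithiated pyranone by loss of the aryloxide on warming, because C3 is hindered and the alkylation may be slow.
- Fallback (allylation, then olefin cross-metathesis): it sets out from 10 and rejoins at 13. Lithiation as in step 6 and a quench with allyl bromide, which is more reactive and gives the same product by either SN2 or SN2′ attack, should give 3-allyl-2-[2,4-bis(methoxymethoxy)phenyl]-7-methoxy-5-(methoxymethoxy)chromen-4-one F6. Cross-metathesis of F6 with excess 2-methylbut-2-ene (second-generation ruthenium NHC benzylidene catalyst, CH2Cl2, 40 °C) should give 13.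

**Step 7.**
- Risk: addition of acid or methanol across the prenyl alkene, or cyclisation of the freed 2′-hydroxyl onto the tertiary cation, if the two ring B acetals need stronger acid than expected.
- Fallback (acid step before the prenyl alkene exists): it sets out from 10 and rejoins at 14. Compound 10 is converted as above into the allyl compound F6, whose terminal alkene is far less easily protonated. Acid cleavage (HCl, MeOH/THF, 40–50 °C) should give 3-allyl-2-(2,4-dihydroxyphenyl)-5-hydroxy-7-methoxychromen-4-one F7. Cross-metathesis of F7 with excess 2-methylbut-2-ene under the same catalyst, which tolerates free phenols, should give 14.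

## Further compounds

F1 | step 4 | 1-(2,6-dihydroxy-4-methoxyphenyl)ethanone (purchased) | CC(=O)c1c(O)cc(OC)cc1O
F2 | step 4 | 1-[2-hydroxy-4-methoxy-6-(methoxymethoxy)phenyl]ethanone | CC(=O)c1c(O)cc(OC)cc1OCOC
F3 | step 4 | (E)-3-[2,4-bis(methoxymethoxy)phenyl]-1-[2-hydroxy-4-methoxy-6-(methoxymethoxy)phenyl]prop-2-en-1-one | COCOc1ccc(/C=C/C(=O)c2c(O)cc(OC)cc2OCOC)c(OCOC)c1
F4 | step 1 | 1-methoxy-3,5-bis(methoxymethoxy)benzene | COCOc1cc(OC)cc(OCOC)c1
F5 | step 1 | 2-iodo-5-methoxy-1,3-bis(methoxymethoxy)benzene | COCOc1cc(OC)cc(OCOC)c1I
F6 | step 6 | 3-allyl-2-[2,4-bis(methoxymethoxy)phenyl]-7-methoxy-5-(methoxymethoxy)chromen-4-one | COCOc1ccc(-c2oc3cc(OC)cc(OCOC)c3c(=O)c2CC=C)c(OCOC)c1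
F7 | step 7 | 3-allyl-2-(2,4-dihydroxyphenyl)-5-hydroxy-7-methoxychromen-4-one | COc1cc(O)c2c(=O)c(CC=C)c(-c3ccc(O)cc3O)oc2c1
A1 | alternative 1 | 7-methoxy-5-(methoxymethoxy)chromen-4-one | COCOc1cc(OC)cc2occc(=O)c12
A2 | alternative 1 | [2,4-bis(methoxymethoxy)phenyl]magnesium bromide | COCOc1ccc([Mg]Br)c(OCOC)c1
A3 | alternative 1 | (±)-trans-2-[2,4-bis(methoxymethoxy)phenyl]-7-methoxy-5-(methoxymethoxy)-3-(3-methylbut-2-enyl)chroman-4-one (relative configuration shown) | COCOc1ccc([C@@H]2Oc3cc(OC)cc(OCOC)c3C(=O)[C@H]2CC=C(C)C)c(OCOC)c1
A4 | alternative 2 | (±)-2-{[1-[2,4-bis(methoxymethoxy)phenyl]-5-methylhex-4-en-2-yn-1-yl]oxy}-4-methoxy-6-(methoxymethoxy)benzaldehyde | COCOc1ccc(C(C#CC=C(C)C)Oc2cc(OC)cc(OCOC)c2C=O)c(OCOC)c1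
A5 | alternative 2 | (±)-(E)-2-[2,4-bis(methoxymethoxy)phenyl]-7-methoxy-5-(methoxymethoxy)-3-(3-methylbut-2-enylidene)chroman-4-one | COCOc1ccc(C2Oc3cc(OC)cc(OCOC)c3C(=O)/C2=C/C=C(C)C)c(OCOC)c1
A6 | alternative 3 | 2-ethynyl-7-methoxy-5-(methoxymethoxy)-3-(3-methylbut-2-enyl)chromen-4-one | COCOc1cc(OC)cc2oc(C#C)c(CC=C(C)C)c(=O)c12
A7 | alternative 3 | 1-methoxy-1,3-bis(trimethylsilyloxy)buta-1,3-diene | COC(O[Si](C)(C)C)=CC(=C)O[Si](C)(C)C
A8 | alternative 3 | 2-(2,4-dihydroxyphenyl)-7-methoxy-5-(methoxymethoxy)-3-(3-methylbut-2-enyl)chromen-4-one | COCOc1cc(OC)cc2oc(-c3ccc(O)cc3O)c(CC=C(C)C)c(=O)c12
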